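## Retrosynthetic overview

1. The target is reached from its diethyl ester 13-O-silyl ether; the exocyclic C16=C17 alkene comes from a C15-oxo-16-methylidene unit (Mannich methylenation of a C15 silyl enol ether, then reductive allylic transposition), and ring B is closed last at C5–C6 by Pd-catalysed ester α-arylation.
2. Rings C and D (the bicyclo[3.2.1]octane) come from one strain-releasing [3,3]-sigmatropic divinylcyclopropane–cycloheptadiene rearrangement that forms C8–C9 (quaternary C8, benzylic C9) from a 6-endo-[(Z)-2-arylvinyl]-2-siloxybicyclo[3.1.0]hex-2-ene.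
3. Enabling feature: the seven-membered ring C8–C9–C11–C12–C13–C16–C15 of the C/D bicycle has C13 opposite the C8–C9 bond and tied to C8 by the one-carbon bridge C14; a C12–C16 bond plus C9=C11 and C8=C15 unsaturation turns it into a cis-divinylcyclopropane (cyclopropane C13–C16–C12 fused to the carbocycle C13–C14–C8–C15–C16).
4. The cyclopropane comes from an enantioselective intramolecular cyclopropanation of a diazoketone onto an (E)-silyl enol ether, whose geometry comes from anti-iodolactonisation of pent-4-ynoic acid; the arene comes from 3-bromo-2-methylphenol; the two are joined by Sonogashira coupling and semi-hydrogenation.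
5. Order of ring formation: benzofuran (ring A with its furan), then cyclopropane and five-membered carbocycle (future ring D), then ring C (key step), then ring B.

Key step: step 14

## Remarks on the chemistry

- Rings B–D are numbered as in gibberellanes: C5 and C10 aryl, C6 bearing carboxyl C7, C8 quaternary, C9 benzylic, C11, C12, C13 carbinol, C14 one-carbon bridge, C15, C16, C17 methylidene. "Pharbinilate" names denote esters of the target with these locants. TBS is tert-butyldimethylsilyl and TES is triethylsilyl.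
- The sense of induction of the copper–bis(oxazoline) catalyst in step 9 cannot be predicted for this substrate; the ligand antipode that gives the (1R,5R,6R) ketone is the one used.
- The alkylation products of step 10 (epimers at the ketone α-carbon) and the ring-B-closed esters from step 15 on (epimers at C6) are carried as mixtures and written without a descriptor at that centre; C6 is fixed in step 22.

## Route

Step 1
Reactants: 1 3-bromo-2-methylphenol
Product: 2 4-bromo-2-hydroxy-3-methylbenzaldehyde
Conditions: MgCl2, Et3N, (CH2O)n, MeCN, reflux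
Reagents that add atoms: paraformaldehyde (formaldehyde unit), C=O
Why: Magnesium-mediated ortho-formylation of the phenol, in which the magnesium phenoxide delivers formaldehyde to the only free ortho position and the benzylic alkoxide is oxidised by a second formaldehyde through hydride transfer.

Step 2
Reactants: 2 4-bromo-2-hydroxy-3-methylbenzaldehyde
Product: 3 4-bromo-2-hydroxy-5-iodo-3-methylbenzaldehyde
Conditions: N-iodosuccinimide, CF3CO2H (cat.), MeCN, 25 °C
Reagents that add atoms: N-iodosuccinimide, O=C1CCC(=O)N1I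
Why: Electrophilic aromatic iodination para to the hydroxyl group, the only free position that the phenol activates because both ortho positions are substituted.

Step 3
Reactants: 3 4-bromo-2-hydroxy-5-iodo-3-methylbenzaldehyde; 4 ethyl diazoacetate
Product: 6 ethyl 6-bromo-5-iodo-7-methyl-1-benzofuran-3-carboxylate, via hemiacetal 5 (not isolated)
Conditions: HBF4·OEt2 (10 mol %), CH2Cl2, 25 °C; then conc. H2SO4
Reagents that add atoms: none
Why: Acid-catalysed addition of the diazo ester to the aldehyde with 1,2-aryl shift and loss of N2 gives the 2-hydroxy-2,3-dihydrobenzofuran, which H2SO4 dehydrates to the aromatic benzofuran-3-carboxylate (aldehyde–diazoacetate homologation and cyclodehydration).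

Step 4
Reactants: 7 pent-4-ynoic acid
Product: 8 (E)-5-(iodomethylidene)oxolan-2-one
Conditions: I2, KHCO3, MeCN, 25 °C, dark
Reagents that add atoms: iodine, II
Why: Iodolactonisation by 5-exo-dig attack of the carboxylate on the iodine-activated alkyne, the anti addition fixing the E geometry (iodine cis to the ring CH2) that later becomes the endo orientation on the cyclopropane.

Step 5
Reactants: 8 (E)-5-(iodomethylidene)oxolan-2-one; 9 ethynyltrimethylsilane
Product: 10 (E)-5-[3-(trimethylsilyl)prop-2-yn-1-ylidene]oxolan-2-one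
Conditions: PdCl2(PPh3)2 (3 mol %), CuI (5 mol %), Et3N, THF, 25 °C
Reagents that add atoms: none
Why: Sonogashira coupling of the alkenyl iodide, which proceeds with retention of the alkene geometry.

Step 6
Reactants: 10 (E)-5-[3-(trimethylsilyl)prop-2-yn-1-ylidene]oxolan-2-one
Product: 12 (E)-4-[(tert-butyldimethylsilyl)oxy]-N-methoxy-N-methyl-7-(trimethylsilyl)hept-4-en-6-ynamide, via lithium enolate 11 (not isolated)
Conditions: MeONHMe·HCl, n-BuLi (2 equiv), THF, −78 °C; add 10; then t-BuMe2SiOTf, −78 °C
Reagents that add atoms: N,O-dimethylhydroxylamine hydrochloride, CNOC.Cl; tert-butyldimethylsilyl trifluoromethanesulfonate, CC(C)(C)[Si](C)(C)OS(=O)(=O)C(F)(F)F; n-butyllithium, [Li]CCCC (lithium of 11 only)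
Why: Nucleophilic acyl substitution on the enol ester (Weinreb amide formation) expels the enolate with the geometry that the lactone ring imposed, and O-silylation at −78 °C traps it before it can equilibrate (stereodefined enolate generation from an enol ester).

Step 7
Reactants: 12 (E)-4-[(tert-butyldimethylsilyl)oxy]-N-methoxy-N-methyl-7-(trimethylsilyl)hept-4-en-6-ynamide
Product: 13 (E)-5-[(tert-butyldimethylsilyl)oxy]-8-(trimethylsilyl)oct-5-en-7-yn-2-one
Conditions: MeMgBr, THF, −20 to 0 °C
Reagents that add atoms: methylmagnesium bromide, C[Mg]Br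
Why: Weinreb ketone synthesis by Grignard addition, the chelated tetrahedral intermediate preventing a second addition while the silyl enol ether and the alkynylsilane stay inert.

Step 8
Reactants: 13 (E)-5-[(tert-butyldimethylsilyl)oxy]-8-(trimethylsilyl)oct-5-en-7-yn-2-one
Product: 15 (E)-5-[(tert-butyldimethylsilyl)oxy]-1-diazo-8-(trimethylsilyl)oct-5-en-7-yn-2-one, via trifluoroacetyl diketone 14 (not isolated)
Conditions: LiN(SiMe3)2, THF, −78 °C; CF3CO2CH2CF3; then MsN3, Et3N, H2O, MeCN, 25 °C
Reagents that add atoms: methanesulfonyl azide, CS(=O)(=O)N=[N+]=[N-]; 2,2,2-trifluoroethyl trifluoroacetate, O=C(OCC(F)(F)F)C(F)(F)F (trifluoroacetyl group of 14 only)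
Why: Detrifluoroacetylative diazo transfer, in which the kinetic enolate forms at the methyl group, is acylated, and the activated 1,3-diketone takes the diazo group from the sulfonyl azide with loss of the trifluoroacetyl group.

Step 9
Reactants: 15 (E)-5-[(tert-butyldimethylsilyl)oxy]-1-diazo-8-(trimethylsilyl)oct-5-en-7-yn-2-one
Product: 16 (1R,5R,6R)-5-[(tert-butyldimethylsilyl)oxy]-6-[(trimethylsilyl)ethynyl]bicyclo[3.1.0]hexan-2-one (alkynyl group endo)
Conditions: (CuOTf)2·C6H6 (5 mol %), enantiopure 2,2'-(propane-2,2-diyl)bis(4-tert-butyl-4,5-dihydro-1,3-oxazole) (6 mol %), CH2Cl2, slow addition of 15, 25 °C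
Reagents that add atoms: none
Why: Asymmetric intramolecular cyclopropanation of the electron-rich enol ether by the keto carbenoid on a monovalent copper–bis(oxazoline) catalyst, in which the concerted addition turns the E geometry into the endo alkynyl group at C6 and the ligand selects the alkene face and so fixes the absolute configuration of both bridgeheads.

Step 10
Reactants: 16 (1R,5R,6R)-5-[(tert-butyldimethylsilyl)oxy]-6-[(trimethylsilyl)ethynyl]bicyclo[3.1.0]hexan-2-one; 17 ethyl bromoacetate
Product: 18 ethyl 2-{(1R,5R,6R)-5-[(tert-butyldimethylsilyl)oxy]-2-oxo-6-[(trimethylsilyl)ethynyl]bicyclo[3.1.0]hexan-3-yl}acetate (C3 epimers)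
Conditions: LiN(i-Pr)2, THF, −78 °C; then 17, −78 to −40 °C
Reagents that add atoms: none
Why: Alkylation of the lithium enolate, which can only form at C3 because C1 is a cyclopropane bridgehead; the new stereocentre is formed as a mixture that does not matter because it becomes trigonal in step 12.

Step 11
Reactants: 18 ethyl 2-{(1R,5R,6R)-5-[(tert-butyldimethylsilyl)oxy]-2-oxo-6-[(trimethylsilyl)ethynyl]bicyclo[3.1.0]hexan-3-yl}acetate; 6 ethyl 6-bromo-5-iodo-7-methyl-1-benzofuran-3-carboxylate
Product: 20 ethyl 6-bromo-5-({(1R,5R,6R)-5-[(tert-butyldimethylsilyl)oxy]-3-(2-ethoxy-2-oxoethyl)-2-oxobicyclo[3.1.0]hexan-6-yl}ethynyl)-7-methyl-1-benzofuran-3-carboxylate (C3 epimers), via terminal alkyne 19 (not isolated)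
Conditions: K2CO3, EtOH/THF, 25 °C; then 6, PdCl2(PPh3)2 (3 mol %), CuI (5 mol %), 40 °C
Reagents that add atoms: none
Why: Carbonate-mediated protodesilylation of the alkynylsilane followed in the same flask by Sonogashira coupling, which takes place at the C–I bond and leaves the C–Br bond for step 15.

Step 12
Reactants: 20 ethyl 6-bromo-5-({(1R,5R,6R)-5-[(tert-butyldimethylsilyl)oxy]-3-(2-ethoxy-2-oxoethyl)-2-oxobicyclo[3.1.0]hexan-6-yl}ethynyl)-7-methyl-1-benzofuran-3-carboxylate
Product: 21 ethyl 6-bromo-5-({(1R,5R,6R)-5-[(tert-butyldimethylsilyl)oxy]-3-(2-ethoxy-2-oxoethyl)-2-[(triethylsilyl)oxy]bicyclo[3.1.0]hex-2-en-6-yl}ethynyl)-7-methyl-1-benzofuran-3-carboxylate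
Conditions: KN(SiMe3)2, THF, −78 °C; then Et3SiCl
Reagents that add atoms: chlorotriethylsilane, CC[Si](Cl)(CC)CC
Why: Regiospecific silyl enol ether formation, since the ketone can only enolise towards C3, its α-CH is more acidic than the ester α-CH2, and O-silylation gives the 2-siloxy alkene that serves as the second vinyl group.

Step 13
Reactants: 21 ethyl 6-bromo-5-({(1R,5R,6R)-5-[(tert-butyldimethylsilyl)oxy]-3-(2-ethoxy-2-oxoethyl)-2-[(triethylsilyl)oxy]bicyclo[3.1.0]hex-2-en-6-yl}ethynyl)-7-methyl-1-benzofuran-3-carboxylate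
Product: 22 ethyl 6-bromo-5-[(Z)-2-{(1R,5R,6S)-5-[(tert-butyldimethylsilyl)oxy]-3-(2-ethoxy-2-oxoethyl)-2-[(triethylsilyl)oxy]bicyclo[3.1.0]hex-2-en-6-yl}ethenyl]-7-methyl-1-benzofuran-3-carboxylate (alkenyl group endo)
Conditions: H2 (1 atm), Pd/CaCO3 poisoned with Pb(OAc)2 (Lindlar catalyst), quinoline, EtOAc, 0 °C; filtered cold and used at once
Reagents that add atoms: none
Why: Lindlar semi-hydrogenation adds H2 syn to the alkyne and gives the Z alkene, which places the aryl group on the inside of the cis-divinylcyclopropane.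

Step 14
Reactants: 22 ethyl 6-bromo-5-[(Z)-2-{(1R,5R,6S)-5-[(tert-butyldimethylsilyl)oxy]-3-(2-ethoxy-2-oxoethyl)-2-[(triethylsilyl)oxy]bicyclo[3.1.0]hex-2-en-6-yl}ethenyl]-7-methyl-1-benzofuran-3-carboxylate
Product: 23 ethyl 6-bromo-5-{(1S,2R,5R)-5-[(tert-butyldimethylsilyl)oxy]-1-(2-ethoxy-2-oxoethyl)-7-[(triethylsilyl)oxy]bicyclo[3.2.1]octa-3,6-dien-2-yl}-7-methyl-1-benzofuran-3-carboxylate (aryl group on the side of the one-carbon bridge)
Conditions: toluene (degassed, 0.01 M), Et3N (1 mol %), base-washed glass, 100 °C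
Reagents that add atoms: none
Why: The step is a concerted [3,3]-sigmatropic shift (divinylcyclopropane–cycloheptadiene, that is a strain-driven Cope rearrangement) through the boat transition state that the endo alkenyl group enforces: the C8–C9 σ-bond forms between the termini of the silyl enol ether and of the styrene while the cyclopropane bond C12–C16 breaks, and release of the ring strain (about 27 kcal/mol) makes it irreversible. The closest known reaction type is the thermal rearrangement of 6-endo-alkenylbicyclo[3.1.0]hex-2-enes, and of silyl enol ethers of 2-vinylcyclopropyl ketones, to bicyclo[3.2.1]octa-2,6-dienes. The seven-membered carbocycle C8–C9–C11–C12–C13–C16–C15 and, because C14 already ties C8 to C13, the six-membered ring C are closed together by this suprafacial–suprafacial six-electron pericyclic bond formation, which leaves the former cyclopentene as ring D. The quaternary centre C8 is created on the cyclopentene face that carries the cyclopropane, so its configuration is dictated by C13 and C16 from step 9, and C9 is dictated by the alkene geometry: the Z aryl group sits inside the boat and ends up syn to the one-carbon bridge C14 with H-9 on the concave side, the arrangement of the target that steric approach control would not give. The step needs the sigmatropic shift to outrun the homodienyl 1,5-hydrogen shift from C14 and needs the Z geometry to persist; the first is secured by the endo, cis disposition of the two alkenes and the radical-stabilising siloxy group at C15, which keep the Cope barrier below that of the hydrogen shift, and the second by the concerted mechanism and the exclusion of acid, light and radical initiators. The product carries the enol ether at C15=C16 and the CH2CO2Et and bromoaryl groups gauche on C8 and C9, which is what steps 15 and 17 require.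

Step 15
Reactants: 23 ethyl 6-bromo-5-{(1S,2R,5R)-5-[(tert-butyldimethylsilyl)oxy]-1-(2-ethoxy-2-oxoethyl)-7-[(triethylsilyl)oxy]bicyclo[3.2.1]octa-3,6-dien-2-yl}-7-methyl-1-benzofuran-3-carboxylate
Product: 24 diethyl 13-O-TBS-15-[(triethylsilyl)oxy]-11,12,15,16-tetradehydro-17-norpharbinilate (new C5–C6 bond; C8, C9 and C13 as in the target; C6 epimers)
Conditions: Pd2(dba)3 (5 mol %), [HP(t-Bu)3]BF4 (12 mol %), LiN(SiMe3)2 (2.2 equiv), toluene, 25 to 60 °C
Reagents that add atoms: none
Why: Pd-catalysed intramolecular α-arylation of the ester enolate (oxidative addition of zerovalent palladium into the C–Br bond, enolate binding, reductive elimination from a six-membered palladacycle) closes the five-membered ring B; C6 is formed as an epimer mixture that is equilibrated in step 22.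

Step 16
Reactants: 24 diethyl 13-O-TBS-15-[(triethylsilyl)oxy]-11,12,15,16-tetradehydro-17-norpharbinilate
Product: 25 diethyl 13-O-TBS-15-[(triethylsilyl)oxy]-15,16-didehydro-17-norpharbinilate (C6 epimers)
Conditions: H2 (4 atm), RhCl(PPh3)3 (10 mol %), benzene/EtOH, 40 °C
Reagents that add atoms: none
Why: Homogeneous hydrogenation with RhCl(PPh3)3, which reduces the cis-disubstituted C11=C12 bond and leaves the trisubstituted silyl enol ether, the benzofuran and the esters untouched.

Step 17
Reactants: 25 diethyl 13-O-TBS-15-[(triethylsilyl)oxy]-15,16-didehydro-17-norpharbinilate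
Product: 28 diethyl 13-O-TBS-15-oxopharbinilate (C6 epimers), via Mannich base 26 (not isolated), via methiodide 27 (not isolated)
Conditions: [Me2N=CH2]I, CH2Cl2, 25 °C; then MeI; then 1,8-diazabicyclo[5.4.0]undec-7-ene (DBU), 25 °C
Reagents that add atoms: dimethyl(methylidene)ammonium iodide, C=[N+](C)C.[I-]; iodomethane, CI (N-methyl group of 27 only)
Why: Mannich reaction of the silyl enol ether at C16 with the iminium salt, N-methylation and E1cB elimination of trimethylamine give the α-methylidene ketone (Eschenmoser methylenation) and so attach C17 to the carbon that the rearrangement delivered as an enol ether.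

Step 18
Reactants: 28 diethyl 13-O-TBS-15-oxopharbinilate
Product: 29 diethyl 13-O-TBS-15-hydroxypharbinilate (C6 and C15 epimers)
Conditions: NaBH4, CeCl3·7H2O, MeOH/THF, −40 °C
Reagents that add atoms: none
Why: Luche reduction, a 1,2-selective hydride addition to the enone; the configuration of the new carbinol is irrelevant because C15 ends as CH2.

Step 19
Reactants: 29 diethyl 13-O-TBS-15-hydroxypharbinilate
Product: 30 diethyl 13-O-TBS-15-[(methoxycarbonyl)oxy]pharbinilate (C6 and C15 epimers)
Conditions: ClCO2Me, pyridine, 4-(dimethylamino)pyridine (cat.), CH2Cl2, 0 to 25 °C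
Reagents that add atoms: methyl chloroformate, COC(=O)Cl
Why: Acylation of the secondary allylic alcohol to the methyl carbonate, the leaving group needed for ionisation by palladium.

Step 20
Reactants: 30 diethyl 13-O-TBS-15-[(methoxycarbonyl)oxy]pharbinilate
Product: 31 diethyl 13-O-TBS-pharbinilate (C6 epimers)
Conditions: Pd(OAc)2 (5 mol %), n-Bu3P (20 mol %), HCO2NH4, 1,4-dioxane, 90 °C
Reagents that add atoms: none
Why: Pd-catalysed formate reduction of the allylic carbonate (Tsuji reduction), in which decarboxylation of the π-allylpalladium formate delivers hydride to the more substituted allyl terminus C15 and leaves the exocyclic C16=C17 alkene.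

Step 21
Reactants: 31 diethyl 13-O-TBS-pharbinilate
Product: 32 diethyl pharbinilate (C6 epimers)
Conditions: Bu4NF, THF, 50 °C
Reagents that add atoms: none
Why: Fluoride-mediated desilylation of the tertiary silyl ether under conditions that touch neither the esters nor the alkene.

Step 22
Reactants: 32 diethyl pharbinilate (C6 epimers)
Product: 34 pharbinilic acid, via (6R)-diester 33 (not isolated)
Conditions: NaOEt (20 mol %), EtOH, 60 °C; then KOH, H2O, 80 °C; then 1 M HCl to pH 3, 0 °C
Reagents that add atoms: potassium hydroxide, [K+].[OH-] (one oxygen of each carboxyl group)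
Why: Base epimerisation followed by saponification: ethoxide equilibrates the benzylic, ester-activated C6 centre to the more stable epimer (ester on the face of ring B away from ring C and cis to H-9, the configuration of the target) and hydroxide then cleaves both esters, the tertiary allylic alcohol and the exocyclic alkene being stable to base.

## Compound list

1 | 3-bromo-2-methylphenol | Cc1c(O)cccc1Br | starting material
2 | 4-bromo-2-hydroxy-3-methylbenzaldehyde | O=Cc1ccc(Br)c(C)c1O | intermediate
3 | 4-bromo-2-hydroxy-5-iodo-3-methylbenzaldehyde | O=Cc1cc(I)c(Br)c(C)c1O | intermediate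
4 | ethyl diazoacetate | CCOC(=O)C=[N+]=[N-] | starting material
5 | ethyl 6-bromo-2-hydroxy-5-iodo-7-methyl-2,3-dihydro-1-benzofuran-3-carboxylate (hemiacetal, diastereomer mixture) | CCOC(=O)C1C(O)Oc2c(C)c(Br)c(I)cc12 | intermediate
6 | ethyl 6-bromo-5-iodo-7-methyl-1-benzofuran-3-carboxylate | CCOC(=O)c1coc2c(C)c(Br)c(I)cc12 | intermediate
7 | pent-4-ynoic acid | OC(=O)CCC#C | starting material
8 | (E)-5-(iodomethylidene)oxolan-2-one | O=C1CC/C(=C\I)O1 | intermediate
9 | ethynyltrimethylsilane | C#C[Si](C)(C)C | starting material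
10 | (E)-5-[3-(trimethylsilyl)prop-2-yn-1-ylidene]oxolan-2-one | O=C1CC/C(=C\C#C[Si](C)(C)C)O1 | intermediate
11 | lithium (E)-enolate of N-methoxy-N-methyl-4-oxo-7-(trimethylsilyl)hept-6-ynamide (C4=C5 enolate, alkynyl cis to the CH2CH2 chain) | [Li+].CON(C)C(=O)CC/C([O-])=C\C#C[Si](C)(C)C | intermediate
12 | (E)-4-[(tert-butyldimethylsilyl)oxy]-N-methoxy-N-methyl-7-(trimethylsilyl)hept-4-en-6-ynamide | CON(C)C(=O)CC/C(O[Si](C)(C)C(C)(C)C)=C\C#C[Si](C)(C)C | intermediate
13 | (E)-5-[(tert-butyldimethylsilyl)oxy]-8-(trimethylsilyl)oct-5-en-7-yn-2-one | CC(=O)CC/C(O[Si](C)(C)C(C)(C)C)=C\C#C[Si](C)(C)C | intermediate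
14 | (E)-7-[(tert-butyldimethylsilyl)oxy]-1,1,1-trifluoro-10-(trimethylsilyl)dec-7-en-9-yne-2,4-dione | O=C(CC(=O)CC/C(O[Si](C)(C)C(C)(C)C)=C\C#C[Si](C)(C)C)C(F)(F)F | intermediate
15 | (E)-5-[(tert-butyldimethylsilyl)oxy]-1-diazo-8-(trimethylsilyl)oct-5-en-7-yn-2-one | [N-]=[N+]=CC(=O)CC/C(O[Si](C)(C)C(C)(C)C)=C\C#C[Si](C)(C)C | intermediate
16 | (1R,5R,6R)-5-[(tert-butyldimethylsilyl)oxy]-6-[(trimethylsilyl)ethynyl]bicyclo[3.1.0]hexan-2-one (alkynyl endo) | C1C(=O)[C@@H]2[C@H](C#C[Si](C)(C)C)[C@]2(O[Si](C)(C)C(C)(C)C)C1 | intermediate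
17 | ethyl bromoacetate | CCOC(=O)CBr | starting material
18 | ethyl 2-{(1R,5R,6R)-5-[(tert-butyldimethylsilyl)oxy]-2-oxo-6-[(trimethylsilyl)ethynyl]bicyclo[3.1.0]hexan-3-yl}acetate (C3 epimers) | CCOC(=O)CC1C(=O)[C@@H]2[C@H](C#C[Si](C)(C)C)[C@]2(O[Si](C)(C)C(C)(C)C)C1 | intermediate
19 | ethyl 2-{(1R,5R,6R)-5-[(tert-butyldimethylsilyl)oxy]-6-ethynyl-2-oxobicyclo[3.1.0]hexan-3-yl}acetate (C3 epimers) | CCOC(=O)CC1C(=O)[C@@H]2[C@H](C#C)[C@]2(O[Si](C)(C)C(C)(C)C)C1 | intermediate
20 | ethyl 6-bromo-5-({(1R,5R,6R)-5-[(tert-butyldimethylsilyl)oxy]-3-(2-ethoxy-2-oxoethyl)-2-oxobicyclo[3.1.0]hexan-6-yl}ethynyl)-7-methyl-1-benzofuran-3-carboxylate (C3 epimers) | CCOC(=O)CC1C(=O)[C@@H]2[C@H](C#Cc3cc4c(C(=O)OCC)coc4c(C)c3Br)[C@]2(O[Si](C)(C)C(C)(C)C)C1 | intermediate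
21 | ethyl 6-bromo-5-({(1R,5R,6R)-5-[(tert-butyldimethylsilyl)oxy]-3-(2-ethoxy-2-oxoethyl)-2-[(triethylsilyl)oxy]bicyclo[3.1.0]hex-2-en-6-yl}ethynyl)-7-methyl-1-benzofuran-3-carboxylate | CCOC(=O)CC1=C(O[Si](CC)(CC)CC)[C@@H]2[C@H](C#Cc3cc4c(C(=O)OCC)coc4c(C)c3Br)[C@]2(O[Si](C)(C)C(C)(C)C)C1 | intermediate
22 | ethyl 6-bromo-5-[(Z)-2-{(1R,5R,6S)-5-[(tert-butyldimethylsilyl)oxy]-3-(2-ethoxy-2-oxoethyl)-2-[(triethylsilyl)oxy]bicyclo[3.1.0]hex-2-en-6-yl}ethenyl]-7-methyl-1-benzofuran-3-carboxylate (alkenyl endo) | CCOC(=O)CC1=C(O[Si](CC)(CC)CC)[C@@H]2[C@H](/C=C\c3cc4c(C(=O)OCC)coc4c(C)c3Br)[C@]2(O[Si](C)(C)C(C)(C)C)C1 | intermediate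
23 | ethyl 6-bromo-5-{(1S,2R,5R)-5-[(tert-butyldimethylsilyl)oxy]-1-(2-ethoxy-2-oxoethyl)-7-[(triethylsilyl)oxy]bicyclo[3.2.1]octa-3,6-dien-2-yl}-7-methyl-1-benzofuran-3-carboxylate | C1=C(O[Si](CC)(CC)CC)[C@]2(CC(=O)OCC)C[C@@]1(O[Si](C)(C)C(C)(C)C)C=C[C@H]2c1cc2c(C(=O)OCC)coc2c(C)c1Br | intermediate
24 | diethyl 13-O-TBS-15-[(triethylsilyl)oxy]-11,12,15,16-tetradehydro-17-norpharbinilate (C8, C9, C13 as in 34; C6 epimers) | C1=C(O[Si](CC)(CC)CC)[C@]23C[C@@]1(O[Si](C)(C)C(C)(C)C)C=C[C@H]2c1cc2c(C(=O)OCC)coc2c(C)c1C3C(=O)OCC | intermediate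
25 | diethyl 13-O-TBS-15-[(triethylsilyl)oxy]-15,16-didehydro-17-norpharbinilate (C6 epimers) | C1=C(O[Si](CC)(CC)CC)[C@]23C[C@@]1(O[Si](C)(C)C(C)(C)C)CC[C@H]2c1cc2c(C(=O)OCC)coc2c(C)c1C3C(=O)OCC | intermediate
26 | diethyl 13-O-TBS-17-(dimethylamino)-15-oxo-16,17-dihydropharbinilate (C6 and C16 epimers) | CN(C)CC1C(=O)[C@]23C[C@@]1(O[Si](C)(C)C(C)(C)C)CC[C@H]2c1cc2c(C(=O)OCC)coc2c(C)c1C3C(=O)OCC | intermediate
27 | diethyl 13-O-TBS-15-oxo-17-(trimethylammonio)-16,17-dihydropharbinilate iodide (C6 and C16 epimers) | C[N+](C)(C)CC1C(=O)[C@]23C[C@@]1(O[Si](C)(C)C(C)(C)C)CC[C@H]2c1cc2c(C(=O)OCC)coc2c(C)c1C3C(=O)OCC.[I-] | intermediate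
28 | diethyl 13-O-TBS-15-oxopharbinilate (C6 epimers) | C=C1C(=O)[C@]23C[C@@]1(O[Si](C)(C)C(C)(C)C)CC[C@H]2c1cc2c(C(=O)OCC)coc2c(C)c1C3C(=O)OCC | intermediate
29 | diethyl 13-O-TBS-15-hydroxypharbinilate (C6 and C15 epimers) | C=C1C(O)[C@]23C[C@@]1(O[Si](C)(C)C(C)(C)C)CC[C@H]2c1cc2c(C(=O)OCC)coc2c(C)c1C3C(=O)OCC | intermediate
30 | diethyl 13-O-TBS-15-[(methoxycarbonyl)oxy]pharbinilate (C6 and C15 epimers) | C=C1C(OC(=O)OC)[C@]23C[C@@]1(O[Si](C)(C)C(C)(C)C)CC[C@H]2c1cc2c(C(=O)OCC)coc2c(C)c1C3C(=O)OCC | intermediate
31 | diethyl 13-O-TBS-pharbinilate (C6 epimers) | C=C1C[C@]23C[C@@]1(O[Si](C)(C)C(C)(C)C)CC[C@H]2c1cc2c(C(=O)OCC)coc2c(C)c1C3C(=O)OCC | intermediate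
32 | diethyl pharbinilate (C6 epimers) | C=C1C[C@]23C[C@@]1(O)CC[C@H]2c1cc2c(C(=O)OCC)coc2c(C)c1C3C(=O)OCC | intermediate
33 | diethyl pharbinilate (6R,8S,9R,13S) | C=C1C[C@]23C[C@@]1(O)CC[C@H]2c1cc2c(C(=O)OCC)coc2c(C)c1[C@@H]3C(=O)OCC | intermediate
34 | pharbinilic acid (6R,8S,9R,13S; gibberellane numbering) | C=C1C[C@]23C[C@@]1(O)CC[C@H]2c1cc2c(C(=O)O)coc2c(C)c1[C@@H]3C(=O)O | target

## Step count and risks

Total step count: 22. Longest linear sequence: 19 steps (steps 4 to 22, from pent-4-ynoic acid 7).

The three steps most likely to fail: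

1. Step 9. The carbenoid may add to the two faces of the enol ether with too little discrimination, and the Lewis-acidic copper may open the donor–acceptor cyclopropane once it is formed. The fallback sets out from 15 and comes back at 16. Cyclisation of 15 with the achiral catalyst Rh2(OAc)4 (CH2Cl2, 25 °C) should give the racemate, that is 16 together with its mirror image (1S,5S,6S)-5-[(tert-butyldimethylsilyl)oxy]-6-[(trimethylsilyl)ethynyl]bicyclo[3.1.0]hexan-2-one F1. Condensation with (S)-1-amino-2-(methoxymethyl)pyrrolidine (benzene, molecular sieves, 25 °C) converts the pair into two diastereomeric hydrazones, the (S)-1-amino-2-(methoxymethyl)pyrrolidine hydrazone of 16 F2 and the corresponding hydrazone of the mirror-image ketone F3, which are separated by chromatography. Cleavage of F2 with CuCl2 in aqueous THF at pH 7 returns enantiopure 16.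

2. Step 15. Oxidative addition into the doubly ortho-substituted C–Br bond and reductive elimination at the neopentyl-type enolate may be slow, so that proto-debromination takes over. The fallback sets out from 23 and comes back at 24. Ring B is closed without palladium by photostimulated radical-nucleophilic aromatic substitution (SRN1): the potassium enolate of the ester (KOt-Bu, liquid NH3/THF, −33 °C, 350 nm) transfers an electron to the aryl bromide, the aryl radical left after loss of bromide is trapped by the tethered enolate carbon, and the product radical anion carries the chain. No new compound is involved (F0).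

3. Step 6. The enolate released from the lactone is conjugated to the alkyne and may lose its geometry through its allenyl resonance form before it is silylated, which would place the alkynyl group on the convex face of the cyclopropane. The fallback sets out from 8 and comes back at 12 by reversing the order of events. 8 is opened with LiN(OMe)Me (THF, −78 °C) to the lithium (E)-enolate of 5-iodo-N-methoxy-N-methyl-4-oxopentanamide F4, an α-iodo enolate that has no alkyne to delocalise into and so holds its geometry. Silylation with t-BuMe2SiOTf gives (E)-4-[(tert-butyldimethylsilyl)oxy]-5-iodo-N-methoxy-N-methylpent-4-enamide F5, and Sonogashira coupling of F5 with 9 (PdCl2(PPh3)2, CuI, Et3N, THF, 25 °C) then gives 12 with retention.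

Further compounds
F1 | step 9 | (1S,5S,6S)-5-[(tert-butyldimethylsilyl)oxy]-6-[(trimethylsilyl)ethynyl]bicyclo[3.1.0]hexan-2-one | C1C(=O)[C@H]2[C@@H](C#C[Si](C)(C)C)[C@@]2(O[Si](C)(C)C(C)(C)C)C1
F2 | step 9 | (S)-1-amino-2-(methoxymethyl)pyrrolidine hydrazone of 16 | C1C(=NN2CCC[C@H]2COC)[C@@H]3[C@H](C#C[Si](C)(C)C)[C@]3(O[Si](C)(C)C(C)(C)C)C1
F3 | step 9 | (S)-1-amino-2-(methoxymethyl)pyrrolidine hydrazone of F1 | C1C(=NN2CCC[C@H]2COC)[C@H]3[C@@H](C#C[Si](C)(C)C)[C@@]3(O[Si](C)(C)C(C)(C)C)C1
F0 | step 15 | none | none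
F4 | step 6 | lithium (E)-enolate of 5-iodo-N-methoxy-N-methyl-4-oxopentanamide | [Li+].CON(C)C(=O)CC/C([O-])=C\I
F5 | step 6 | (E)-4-[(tert-butyldimethylsilyl)oxy]-5-iodo-N-methoxy-N-methylpent-4-enamide | CON(C)C(=O)CC/C(O[Si](C)(C)C(C)(C)C)=C\I
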